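**Retrosynthetic overview**
1. Target 22 ⇐ desilylation of 21 ⇐ Wittig olefination (C7=C8) of the acyclic C15 phosphonium salt 17 with the C35 apo-aldehyde 19.
2. 19 ⇐ Julia–Kocienski olefination (C7'=C8') of ring sulfone 8 with one formyl group of commercial C20 crocetin dialdehyde 18.
3. 8 ⇐ chiral Brønsted acid (imidodiphosphorimidate) catalysed hydroxyprenylative cation–olefin cyclisation of achiral neryl sulfone 4 with allylic acetate 7; this forms C2'–C1'' and C1'–C6' and sets both ring stereocentres.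
4. 17 ⇐ diol 16 ⇐ ester 14 ⇐ aldehyde 13 ⇐ imidazolidinone-catalysed conjugate addition of dienyl trifluoroborate 11 to ethyl 4-oxobutenoate 12 (sets C2).
5. Ring order: the single carbocycle is closed early (step 5); the polyene is assembled last, from the C20 centre outwards.

Assumption: carotenoid locants are used (C1–C15 acyclic half, primed ring half, side chain C1''–C4'' on C2'); the SMILES is read as (2R,2'S,6'R) with the C2' and C6' ring substituents trans; compounds 1, 5, 9, 12 and 18 are taken as purchasable.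

**Step 1**
Reactants: 1 nerol
Product: 2 5-{[(2Z)-3,7-dimethylocta-2,6-dien-1-yl]sulfanyl}-1-phenyl-1H-tetrazole
Conditions: 1-phenyl-1H-tetrazole-5-thiol, PPh3, DIAD, THF, 0 °C to rt
Reagents that add atoms: 1-phenyl-1H-tetrazole-5-thiol, Sc1nnnn1-c1ccccc1
Why: Mitsunobu thioetherification of the primary allylic alcohol proceeds by SN2 at CH2, so the 2Z geometry is kept and no stereocentre is involved.

**Step 2**
Reactants: 2 neryl tetrazolyl sulfide
Product: 4 5-{[(2Z)-3,7-dimethylocta-2,6-dien-1-yl]sulfonyl}-1-phenyl-1H-tetrazole, via neryl tetrazolyl sulfoxide 3 (not isolated)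
Conditions: (NH4)6Mo7O24·4H2O (10 mol %), 30 % H2O2, EtOH, 0 °C to rt
Reagents that add atoms: hydrogen peroxide, OO
Why: Molybdate-catalysed peroxide oxidation of the sulfide to the sulfone is chemoselective over the trisubstituted alkenes (standard preparation of Julia–Kocienski sulfones).

**Step 3**
Reactants: 5 prenyl acetate
Product: 6 (2E)-4-hydroxy-3-methylbut-2-en-1-yl acetate
Conditions: SeO2 (10 mol %), t-BuOOH, salicylic acid (10 mol %), CH2Cl2, rt
Reagents that add atoms: tert-butyl hydroperoxide, CC(C)(C)OO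
Why: Sharpless-type selenium dioxide allylic oxidation (ene reaction then [2,3]-shift) hydroxylates the methyl group trans to the CH2OAc chain, giving the E-allylic alcohol.

**Step 4**
Reactants: 6 (2E)-4-hydroxy-3-methylbut-2-en-1-yl acetate
Product: 7 (2E)-4-{[tert-butyl(diphenyl)silyl]oxy}-3-methylbut-2-en-1-yl acetate
Conditions: TBDPSCl, imidazole, CH2Cl2, 0 °C to rt
Reagents that add atoms: tert-butyl(chloro)diphenylsilane, CC(C)(C)[Si](Cl)(c1ccccc1)c1ccccc1
Why: Silylation gives an acid-robust, non-participating ether, so only the acetate end can ionise in step 5.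

**Step 5**
Reactants: 4 neryl tetrazolyl sulfone (2 equiv); 7 silyloxy allylic acetate (1 equiv)
Product: 8 5-({(1R,5S)-5-[(2E)-4-{[tert-butyl(diphenyl)silyl]oxy}-3-methylbut-2-en-1-yl]-2,6,6-trimethylcyclohex-2-en-1-yl}methanesulfonyl)-1-phenyl-1H-tetrazole
Conditions: imidodiphosphorimidate Brønsted acid (two homochiral 3,3'-bis[3,5-bis(trifluoromethyl)phenyl]-BINOL units, N,N'-bis(trifluoromethanesulfonyl) core; 5 mol %; catalyst enantiomer chosen for the (1R,5S) product), CH2Cl2/(CF3)2CHOH 4:1, −40 °C, 48 h; Et3N quench; excess 4 recovered. The sense of induction must be confirmed on the first run.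
Reagents that add atoms: none
Why: Proposed new method: the confined, strongly acidic chiral phosphorimidate ionises allylic acetate 7 to an E-configured 1-methyl-1-(silyloxymethyl)allyl cation held as a contact ion pair in the chiral anion; the electron-rich Me2C=CH terminus of 4 attacks its unhindered CH2 end through C6 (the 2,3-alkene of 4 is deactivated by the allylic sulfone, and the alkenes of 7 and of the product by the allylic silyl ether); the 2Z-alkene then adds anti to the developing tertiary cation through a chair (new side chain equatorial, CH2SO2 axial, hence the 1,5-trans ring) and the anion removes the axial C–H next to the cationic carbon to give the endocyclic alkene and return the proton, with the absolute sense fixed by anion-controlled face selection at the Me2C=CH bond; the closest known reaction types are imidodiphosphorimidate-catalysed proton-initiated enantioselective polyene cyclisations and non-asymmetric acid-mediated prenyl-cation additions to alkenes (the laboratory counterpart of the lycopene elongase/cyclase sequence).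

**Step 6**
Reactants: 9 (2E)-3-methylpent-2-en-4-yn-1-ol
Product: 11 potassium trifluoro[(1E,3E)-5-hydroxy-3-methylpenta-1,3-dien-1-yl]borate, via O-borylated dienyl pinacolboronate 10 (not isolated)
Conditions: pinacolborane (2.2 equiv), Cp2Zr(H)Cl (5 mol %), Et3N (10 mol %), 60 °C; then aq. KHF2, MeOH, rt
Reagents that add atoms: pinacolborane, [H]B1OC(C)(C)C(C)(C)O1; potassium hydrogen difluoride, [K+].F.[F-]
Why: Zirconium hydride-catalysed syn, anti-Markovnikov hydroboration of the terminal alkyne gives the (1E)-dienylboronate (the OH is borylated transiently), and KHF2 converts it into the trifluoroborate and frees the alcohol.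

**Step 7**
Reactants: 11 dienyl trifluoroborate; 12 ethyl (2E)-4-oxobut-2-enoate
Product: 13 ethyl (2R,3E,5E)-7-hydroxy-5-methyl-2-(2-oxoethyl)hepta-3,5-dienoate
Conditions: (2S,5S)-5-benzyl-2-tert-butyl-3-methylimidazolidin-4-one·HCl (20 mol %), HF (1 equiv, 48 % aq.), DME, −20 °C
Reagents that add atoms: none
Why: Iminium-ion catalysis (organocatalytic conjugate vinylation of enals with alkenyl trifluoroborates): the benzyl arm shields one face of the E-iminium, the borate adds ipso at the β-carbon from the open face and loses boron, which sets C2 as R by the face model of the indole/crotonaldehyde precedent.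

**Step 8**
Reactants: 13 aldehyde ester
Product: 14 ethyl (2R,3E,5E)-7-hydroxy-5-methyl-2-(3-methylbut-2-en-1-yl)hepta-3,5-dienoate
Conditions: isopropyltriphenylphosphonium iodide (2.1 equiv), n-BuLi (2.0 equiv), THF, −78 to 0 °C
Reagents that add atoms: isopropyltriphenylphosphonium iodide, CC(C)[P+](c1ccccc1)(c1ccccc1)c1ccccc1.[I-]
Why: Wittig olefination with the non-stabilised isopropylidene ylide turns CH2CHO into the prenyl group; the aldehyde reacts far faster than the ester, and the low temperature protects the α-ester stereocentre.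

**Step 9**
Reactants: 14 prenylated ester
Product: 16 (2E,4E,6R)-6-(2-hydroxypropan-2-yl)-3,9-dimethyldeca-2,4,8-trien-1-ol, via methyl ketone 15 (not isolated)
Conditions: MeMgBr (5 equiv), anhydrous CeCl3 (5 equiv), THF, −78 to 0 °C
Reagents that add atoms: methylmagnesium bromide, C[Mg]Br
Why: Double addition of the weakly basic organocerium reagent to the ester builds the C1 tertiary carbinol without enolising the acidic allylic α-hydrogen, so C2 keeps its configuration.

**Step 10**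
Reactants: 16 diol
Product: 17 [(2E,4E,6R)-6-(2-hydroxypropan-2-yl)-3,9-dimethyldeca-2,4,8-trien-1-yl]triphenylphosphonium bromide
Conditions: PPh3·HBr (1.05 equiv), MeOH, rt, dark
Reagents that add atoms: triphenylphosphine hydrobromide, [Br-].c1ccc(cc1)[PH+](c1ccccc1)c1ccccc1
Why: SN1-type phosphonium salt formation through the pentadienyl cation, which PPh3 captures at the unhindered primary end (the classical C15 Wittig-salt preparation); the non-allylic tertiary alcohol does not ionise under these conditions.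

**Step 11**
Reactants: 8 ring sulfone; 18 crocetin dialdehyde (3 equiv)
Product: 19 (2E,4E,6E,8E,10E,12E,14E,16E)-17-{(1R,5S)-5-[(2E)-4-{[tert-butyl(diphenyl)silyl]oxy}-3-methylbut-2-en-1-yl]-2,6,6-trimethylcyclohex-2-en-1-yl}-2,6,11,15-tetramethylheptadeca-2,4,6,8,10,12,14,16-octaenal
Conditions: KN(SiMe3)2 (1.1 equiv) added to 8 and 18, THF/DME, −78 to −20 °C, dark; NH4Cl quench; excess 18 recovered
Reagents that add atoms: none
Why: Julia–Kocienski olefination (addition, Smiles rearrangement, loss of SO2 and tetrazololate) forms the E C7'=C8' bond; Barbier conditions and excess dialdehyde favour mono-olefination, and the ring stereocentres are not acidic.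

**Step 12**
Reactants: 17 phosphonium salt; 19 C35 apo-aldehyde
Product: 21 tert-butyldiphenylsilyl ether of the target, via phosphorus ylide 20 (not isolated)
Conditions: NaOMe (1.2 equiv), CH2Cl2/MeOH, 0 °C to rt, dark; then iodine (I2, 2 mol %), CH2Cl2, daylight, rt; crystallise the all-E isomer
Reagents that add atoms: none
Why: Wittig olefination of the semi-stabilised allylic ylide forms C7=C8 in the presence of the free tertiary alcohol, and iodine-catalysed equilibration converts Z isomers of the conjugated chain into the all-E polyene without touching the isolated alkenes.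

**Step 13**
Reactants: 21 silyl ether of the target
Product: 22 CNP0409952.2 (target)
Conditions: TBAF (1.5 equiv), THF, 0 °C to rt, argon, dark
Reagents that add atoms: none
Why: Fluoride-mediated desilylation frees the primary allylic alcohol under neutral, non-acidic conditions that the undecaene and the tertiary alcohol tolerate.

**Compound list**
1 | nerol, (2Z)-3,7-dimethylocta-2,6-dien-1-ol | CC(C)=CCC/C(C)=C\CO | starting material
2 | 5-{[(2Z)-3,7-dimethylocta-2,6-dien-1-yl]sulfanyl}-1-phenyl-1H-tetrazole | CC(C)=CCC/C(C)=C\CSc1nnnn1-c1ccccc1 | intermediate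
3 | 5-{[(2Z)-3,7-dimethylocta-2,6-dien-1-yl]sulfinyl}-1-phenyl-1H-tetrazole (racemic at sulfur, not isolated) | CC(C)=CCC/C(C)=C\CS(=O)c1nnnn1-c1ccccc1 | intermediate
4 | 5-{[(2Z)-3,7-dimethylocta-2,6-dien-1-yl]sulfonyl}-1-phenyl-1H-tetrazole | CC(C)=CCC/C(C)=C\CS(=O)(=O)c1nnnn1-c1ccccc1 | intermediate
5 | prenyl acetate, 3-methylbut-2-en-1-yl acetate | CC(C)=CCOC(C)=O | starting material
6 | (2E)-4-hydroxy-3-methylbut-2-en-1-yl acetate | CC(=O)OC/C=C(\C)CO | intermediate
7 | (2E)-4-{[tert-butyl(diphenyl)silyl]oxy}-3-methylbut-2-en-1-yl acetate | CC(=O)OC/C=C(\C)CO[Si](c1ccccc1)(c1ccccc1)C(C)(C)C | intermediate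
8 | 5-({(1R,5S)-5-[(2E)-4-{[tert-butyl(diphenyl)silyl]oxy}-3-methylbut-2-en-1-yl]-2,6,6-trimethylcyclohex-2-en-1-yl}methanesulfonyl)-1-phenyl-1H-tetrazole | O=S(=O)(C[C@@H]1C(C)=CC[C@@H](C/C=C(\C)CO[Si](c2ccccc2)(c2ccccc2)C(C)(C)C)C1(C)C)c1nnnn1-c1ccccc1 | intermediate
9 | (2E)-3-methylpent-2-en-4-yn-1-ol | C#C/C(C)=C/CO | starting material
10 | 4,4,5,5-tetramethyl-2-{(1E,3E)-3-methyl-5-[(4,4,5,5-tetramethyl-1,3,2-dioxaborolan-2-yl)oxy]penta-1,3-dien-1-yl}-1,3,2-dioxaborolane (not isolated) | CC1(C)OB(/C=C/C(C)=C/COB2OC(C)(C)C(C)(C)O2)OC1(C)C | intermediate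
11 | potassium trifluoro[(1E,3E)-5-hydroxy-3-methylpenta-1,3-dien-1-yl]borate | OC/C=C(C)/C=C/[B-](F)(F)F.[K+] | intermediate
12 | ethyl (2E)-4-oxobut-2-enoate | CCOC(=O)/C=C/C=O | starting material
13 | ethyl (2R,3E,5E)-7-hydroxy-5-methyl-2-(2-oxoethyl)hepta-3,5-dienoate | CCOC(=O)[C@H](CC=O)/C=C/C(C)=C/CO | intermediate
14 | ethyl (2R,3E,5E)-7-hydroxy-5-methyl-2-(3-methylbut-2-en-1-yl)hepta-3,5-dienoate | CCOC(=O)[C@H](CC=C(C)C)/C=C/C(C)=C/CO | intermediate
15 | (3R,4E,6E)-8-hydroxy-6-methyl-3-(3-methylbut-2-en-1-yl)octa-4,6-dien-2-one (not isolated) | CC(=O)[C@H](CC=C(C)C)/C=C/C(C)=C/CO | intermediate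
16 | (2E,4E,6R)-6-(2-hydroxypropan-2-yl)-3,9-dimethyldeca-2,4,8-trien-1-ol | CC(C)=CC[C@H](/C=C/C(C)=C/CO)C(C)(C)O | intermediate
17 | [(2E,4E,6R)-6-(2-hydroxypropan-2-yl)-3,9-dimethyldeca-2,4,8-trien-1-yl]triphenylphosphonium bromide | CC(C)=CC[C@H](/C=C/C(C)=C/C[P+](c1ccccc1)(c1ccccc1)c1ccccc1)C(C)(C)O.[Br-] | intermediate
18 | crocetin dialdehyde, (2E,4E,6E,8E,10E,12E,14E)-2,6,11,15-tetramethylhexadeca-2,4,6,8,10,12,14-heptaenedial | O=C/C(C)=C/C=C/C(C)=C/C=C/C=C(C)/C=C/C=C(C)/C=O | starting material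
19 | (2E,4E,6E,8E,10E,12E,14E,16E)-17-{(1R,5S)-5-[(2E)-4-{[tert-butyl(diphenyl)silyl]oxy}-3-methylbut-2-en-1-yl]-2,6,6-trimethylcyclohex-2-en-1-yl}-2,6,11,15-tetramethylheptadeca-2,4,6,8,10,12,14,16-octaenal | O=C/C(C)=C/C=C/C(C)=C/C=C/C=C(C)/C=C/C=C(C)/C=C/[C@@H]1C(C)=CC[C@@H](C/C=C(\C)CO[Si](c2ccccc2)(c2ccccc2)C(C)(C)C)C1(C)C | intermediate
20 | [(2E,4E,6R)-6-(2-hydroxypropan-2-yl)-3,9-dimethyldeca-2,4,8-trien-1-ylidene]triphenylphosphorane (not isolated) | CC(C)=CC[C@H](/C=C/C(C)=C/C=P(c1ccccc1)(c1ccccc1)c1ccccc1)C(C)(C)O | intermediate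
21 | (2R,2'S,6'R)-target with the C4'' hydroxyl as its tert-butyldiphenylsilyl ether, all-E | CC(C)=CC[C@H](/C=C/C(C)=C/C=C/C(C)=C/C=C/C(C)=C/C=C/C=C(C)/C=C/C=C(C)/C=C/[C@@H]1C(C)=CC[C@@H](C/C=C(\C)CO[Si](c2ccccc2)(c2ccccc2)C(C)(C)C)C1(C)C)C(C)(C)O | intermediate
22 | CNP0409952.2, (2R,2'S,6'R)-2'-[(2E)-4-hydroxy-3-methylbut-2-en-1-yl]-2-(3-methylbut-2-en-1-yl)-3,4-didehydro-1,2-dihydro-ψ,ε-caroten-1-ol | CC(C)=CC[C@H](/C=C/C(C)=C/C=C/C(C)=C/C=C/C(C)=C/C=C/C=C(C)/C=C/C=C(C)/C=C/[C@@H]1C(C)=CC[C@@H](C/C=C(\C)CO)C1(C)C)C(C)(C)O | target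

**Step count**
Total: 13 steps. Longest linear sequence: 7 steps (6, 7, 8, 9, 10, 12, 13).

**Three steps most likely to fail**

Step 5 (the proposed new cyclisation). It may give O- or oligo-alkylation, the wrong alkene isomer, or low ee. The fallback sets out from 4 and comes back at 8, using known reactions only. Sulfone 4 is cyclised by the known Lewis-base-catalysed enantioselective bromocyclisation (chiral BINOL-derived N-triflyl thiophosphoramide, 1,3-dibromo-5,5-dimethylhydantoin) to 5-{[(1R,5R)-5-bromo-2,6,6-trimethylcyclohex-2-en-1-yl]methanesulfonyl}-1-phenyl-1H-tetrazole F1. Keck radical allylation (allyltributylstannane Bu3SnCH2CH=CH2, AIBN, benzene, 80 °C) replaces bromine by allyl from the face anti to the axial CH2SO2 group, giving 5-{[(1R,5R)-2,6,6-trimethyl-5-(prop-2-en-1-yl)cyclohex-2-en-1-yl]methanesulfonyl}-1-phenyl-1H-tetrazole F2. Cross-metathesis with methacrolein (second-generation Grubbs catalyst RuCl2(=CHPh)(H2IMes)(PCy3)) gives the E-enal 5-({(1R,5S)-2,6,6-trimethyl-5-[(2E)-3-methyl-4-oxobut-2-en-1-yl]cyclohex-2-en-1-yl}methanesulfonyl)-1-phenyl-1H-tetrazole F3. Luche reduction (NaBH4, CeCl3·7H2O) gives 5-({(1R,5S)-5-[(2E)-4-hydroxy-3-methylbut-2-en-1-yl]-2,6,6-trimethylcyclohex-2-en-1-yl}methanesulfonyl)-1-phenyl-1H-tetrazole F4, which is silylated as in step 4 to give 8.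

Step 7 (a dienyl borate on a β-ester enal). Attack through the distal diene carbon or low ee is possible. The fallback sets out from 12 and comes back at 17; it uses a plain 2-substituted vinyl borate, the nucleophile type for which the reaction was developed, and builds C5–C7 stepwise. Achiral 2-ethynyl-2-methyl-1,3-dioxolane is hydroborated as in step 6 to 4,4,5,5-tetramethyl-2-[(E)-2-(2-methyl-1,3-dioxolan-2-yl)ethenyl]-1,3,2-dioxaborolane F5 and converted with KHF2 into potassium trifluoro[(E)-2-(2-methyl-1,3-dioxolan-2-yl)ethenyl]borate F6. Addition of F6 to 12 under the step 7 conditions gives ethyl (2R,3E)-4-(2-methyl-1,3-dioxolan-2-yl)-2-(2-oxoethyl)but-3-enoate F7. The Wittig reaction of step 8 gives ethyl (2R)-5-methyl-2-[(E)-2-(2-methyl-1,3-dioxolan-2-yl)ethenyl]hex-4-enoate F8. MeMgBr/CeCl3 gives (3R)-2,6-dimethyl-3-[(E)-2-(2-methyl-1,3-dioxolan-2-yl)ethenyl]hept-5-en-2-ol F9, and dilute aqueous acid unmasks (3E,5R)-5-(2-hydroxypropan-2-yl)-8-methylnona-3,7-dien-2-one F10. Vinylmagnesium bromide gives (4E,6R)-6-(2-hydroxypropan-2-yl)-3,9-dimethyldeca-1,4,8-trien-3-ol F11 (both C3 epimers), and PPh3·HBr with allylic transposition gives 17.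

Step 10 (acid-mediated salt formation next to a tertiary alcohol and a prenyl group, with an ambident pentadienyl cation). The fallback sets out from 16 and comes back at 21, replacing the ylide by a sulfone and so also replacing step 12. Mitsunobu reaction of the primary allylic alcohol of 16 with 1-phenyl-1H-tetrazole-5-thiol gives (3R,4E,6E)-2,6-dimethyl-3-(3-methylbut-2-en-1-yl)-8-[(1-phenyl-1H-tetrazol-5-yl)sulfanyl]octa-4,6-dien-2-ol F12. Molybdate/H2O2 oxidation gives (3R,4E,6E)-2,6-dimethyl-3-(3-methylbut-2-en-1-yl)-8-[(1-phenyl-1H-tetrazol-5-yl)sulfonyl]octa-4,6-dien-2-ol F13. Julia–Kocienski olefination of F13 with 19 (KN(SiMe3)2, THF, −78 °C), followed by iodine equilibration, gives 21.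

**Further compounds**
F1 | step 5 | 5-{[(1R,5R)-5-bromo-2,6,6-trimethylcyclohex-2-en-1-yl]methanesulfonyl}-1-phenyl-1H-tetrazole | O=S(=O)(C[C@@H]1C(C)=CC[C@@H](Br)C1(C)C)c1nnnn1-c1ccccc1
F2 | step 5 | 5-{[(1R,5R)-2,6,6-trimethyl-5-(prop-2-en-1-yl)cyclohex-2-en-1-yl]methanesulfonyl}-1-phenyl-1H-tetrazole | O=S(=O)(C[C@@H]1C(C)=CC[C@@H](CC=C)C1(C)C)c1nnnn1-c1ccccc1
F3 | step 5 | 5-({(1R,5S)-2,6,6-trimethyl-5-[(2E)-3-methyl-4-oxobut-2-en-1-yl]cyclohex-2-en-1-yl}methanesulfonyl)-1-phenyl-1H-tetrazole | O=S(=O)(C[C@@H]1C(C)=CC[C@@H](C/C=C(\C)C=O)C1(C)C)c1nnnn1-c1ccccc1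
F4 | step 5 | 5-({(1R,5S)-5-[(2E)-4-hydroxy-3-methylbut-2-en-1-yl]-2,6,6-trimethylcyclohex-2-en-1-yl}methanesulfonyl)-1-phenyl-1H-tetrazole | O=S(=O)(C[C@@H]1C(C)=CC[C@@H](C/C=C(\C)CO)C1(C)C)c1nnnn1-c1ccccc1
F5 | step 7 | 4,4,5,5-tetramethyl-2-[(E)-2-(2-methyl-1,3-dioxolan-2-yl)ethenyl]-1,3,2-dioxaborolane | CC1(/C=C/B2OC(C)(C)C(C)(C)O2)OCCO1
F6 | step 7 | potassium trifluoro[(E)-2-(2-methyl-1,3-dioxolan-2-yl)ethenyl]borate | CC1(/C=C/[B-](F)(F)F)OCCO1.[K+]
F7 | step 7 | ethyl (2R,3E)-4-(2-methyl-1,3-dioxolan-2-yl)-2-(2-oxoethyl)but-3-enoate | CCOC(=O)[C@H](CC=O)/C=C/C1(C)OCCO1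
F8 | step 7 | ethyl (2R)-5-methyl-2-[(E)-2-(2-methyl-1,3-dioxolan-2-yl)ethenyl]hex-4-enoate | CCOC(=O)[C@H](CC=C(C)C)/C=C/C1(C)OCCO1
F9 | step 7 | (3R)-2,6-dimethyl-3-[(E)-2-(2-methyl-1,3-dioxolan-2-yl)ethenyl]hept-5-en-2-ol | CC(C)=CC[C@H](/C=C/C1(C)OCCO1)C(C)(C)O
F10 | step 7 | (3E,5R)-5-(2-hydroxypropan-2-yl)-8-methylnona-3,7-dien-2-one | CC(C)=CC[C@H](/C=C/C(C)=O)C(C)(C)O
F11 | step 7 | (4E,6R)-6-(2-hydroxypropan-2-yl)-3,9-dimethyldeca-1,4,8-trien-3-ol (both C3 epimers) | CC(C)=CC[C@H](/C=C/C(C)(O)C=C)C(C)(C)O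
F12 | step 10 | (3R,4E,6E)-2,6-dimethyl-3-(3-methylbut-2-en-1-yl)-8-[(1-phenyl-1H-tetrazol-5-yl)sulfanyl]octa-4,6-dien-2-ol | CC(C)=CC[C@H](/C=C/C(C)=C/CSc1nnnn1-c1ccccc1)C(C)(C)O
F13 | step 10 | (3R,4E,6E)-2,6-dimethyl-3-(3-methylbut-2-en-1-yl)-8-[(1-phenyl-1H-tetrazol-5-yl)sulfonyl]octa-4,6-dien-2-ol | CC(C)=CC[C@H](/C=C/C(C)=C/CS(=O)(=O)c1nnnn1-c1ccccc1)C(C)(C)O
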